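**Retrosynthetic overview**

1. The strategy rests on the γ-butyrolactone ring of target 18 (O1, C2(=O), C3, C4, C5): the adjacent ring carbons C3 (α to the carbonyl) and C4 (β) each carry one exocyclic benzylic CH2, trans to each other, and C5 is a plain OCH2. This is the pattern of a butenolide that accepts at C4 and donates at C3.
2. Disconnections: C4–CH2Ar by conjugate addition of lithiated dithiane 12 (the dithiane carbon is the masked benzylic CH2) and C3–CH2Ar' by alkylation of the resulting enolate with bromide 11, both on chiral butenolide 6, whose menthyloxy acetal carbon is the masked C5 methylene.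
3. Ring order: the lactone ring is made first as hydroxybutenolide 3 from furfural and resolved as menthyl acetal 6. No ring closes in the key step. The lactone is opened and re-closed once, in step 8.
4. End game: desulfurisation (14 to 15), reductive excision of the acetal (15 to 17), hydrogenolysis of the two benzyl ethers (17 to 18).

Key step: step 6

Remark: the lactone is numbered O1, C2(=O), C3, C4, C5 throughout; l-menthyl is the (1R,2S,5R)-2-isopropyl-5-methylcyclohexyl group of (−)-menthol 4; hemiacetal 3 is racemic and its C5 centre is fixed only in step 2.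

**Route**

Step 1
Reactants: 1 furfural
Product: 3 5-hydroxyfuran-2(5H)-one (racemic), via furfural endoperoxide 2 (not isolated)
Conditions: O2, visible light, rose bengal (cat.), MeOH, 20–25 °C
Reagents that add atoms: dioxygen (O=O)
Why: Dye-sensitised photooxygenation, in which singlet oxygen adds across C2/C5 of the furan in a [4+2] cycloaddition to give endoperoxide 2 and methanol then attacks the formyl group so that fragmentation expels it as the formate ester and leaves the γ-hydroxybutenolide, whose C5 is formed racemic and is resolved in step 2.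

Step 2
Reactants: 3 5-hydroxyfuran-2(5H)-one; 4 (−)-menthol
Product: 6 (5R)-5-(l-menthyloxy)furan-2(5H)-one, via (5S)-5-(l-menthyloxy)furan-2(5H)-one 5 (not isolated)
Conditions: camphorsulfonic acid (cat.), toluene, reflux, Dean–Stark; crystallise from petroleum ether, −20 °C; mother liquor re-equilibrated with cat. TsOH and recrystallised
Reagents that add atoms: none
Why: Acid-catalysed acetalisation of the pseudo-acid through the ring acyloxycarbenium ion gives both C5 epimers, and because the acetal centre equilibrates under acid while the 5R epimer should be the one that crystallises, repeated equilibration and crystallisation should funnel epimer 5 into 6 (crystallisation-driven diastereomer resolution), which fixes the 5R centre.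

Step 3
Reactants: 7 veratraldehyde
Product: 8 2-(3,4-dimethoxyphenyl)-1,3-dithiane
Conditions: HS(CH2)3SH, BF3·OEt2 (cat.), CH2Cl2, 0 °C → rt
Reagents that add atoms: propane-1,3-dithiol (SCCCS)
Why: Lewis-acid-catalysed dithioacetalisation of an aromatic aldehyde, driven by formation of the six-membered dithiane, with the aryl methyl ethers inert to catalytic BF3 at this temperature.

Step 4
Reactants: 9 3,4-bis(benzyloxy)benzaldehyde
Product: 10 3,4-bis(benzyloxy)benzyl alcohol
Conditions: NaBH4, MeOH/THF, 0 °C → rt
Reagents that add atoms: none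
Why: Borohydride reduction of an aromatic aldehyde to the benzylic alcohol, which leaves the aryl benzyl ethers untouched.

Step 5
Reactants: 10 3,4-bis(benzyloxy)benzyl alcohol
Product: 11 3,4-bis(benzyloxy)benzyl bromide
Conditions: PBr3, Et2O, 0 °C; used fresh
Reagents that add atoms: phosphorus tribromide (BrP(Br)Br)
Why: Bromination of a benzylic alcohol with PBr3 (displacement of the phosphite ester by bromide) is fast for an electron-rich benzylic position at 0 °C and should leave the aryl benzyl ethers intact.

Step 6
Reactants: 8 2-(3,4-dimethoxyphenyl)-1,3-dithiane; 6 (5R)-5-(l-menthyloxy)furan-2(5H)-one; 11 3,4-bis(benzyloxy)benzyl bromide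
Product: 14 (3R,4R,5R)-3-[3,4-bis(benzyloxy)benzyl]-4-[2-(3,4-dimethoxyphenyl)-1,3-dithian-2-yl]-5-(l-menthyloxy)dihydrofuran-2(3H)-one, via 2-lithio-2-(3,4-dimethoxyphenyl)-1,3-dithiane 12 (not isolated), via lithium enolate of the 1,4-adduct 13 (not isolated)
Conditions: 8, n-BuLi, THF, −78 → −30 °C; recool, add 6, −78 °C; then 11, TMEDA, −78 °C → rt; aq NH4Cl
Reagents that add atoms: none
Why: Deprotonation of 8 gives the sulfur- and aryl-stabilised carbanion 12 (Corey–Seebach umpolung), which adds in Michael fashion to C4 of butenolide 6 to give lactone enolate 13, and 13 is C-alkylated at C3 by bromide 11 in an SN2 step, so the C4–C(dithiane) and C3–CH2Ar bonds form in one flask and no ring closes. The closest known reaction type is the tandem conjugate addition–enolate alkylation of 2-aryl-2-lithio-1,3-dithianes on 5-alkoxyfuran-2(5H)-ones and on the parent butenolide. The C4 stereocentre is controlled by the C5 acetal centre, since the carbanion should approach the face of the flat ring opposite the menthyloxy group, which gives 4R from the 5R acetal. The C3 stereocentre is controlled by C4, since the enolate should be benzylated on the face opposite the bulky quaternary dithianyl group, which gives the 3,4-trans (3R) lactone. The step needs 1,4- over 1,2-addition, which the soft delocalised benzylic dithiane anion and the unhindered β-carbon of the butenolide should secure, and it needs C-monoalkylation over O-alkylation or proton transfer, which the reactive benzylic bromide, TMEDA activation of the lithium enolate and the hindered tertiary C3–H of the product should secure.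

Step 7
Reactants: 14 (3R,4R,5R)-3-[3,4-bis(benzyloxy)benzyl]-4-[2-(3,4-dimethoxyphenyl)-1,3-dithian-2-yl]-5-(l-menthyloxy)dihydrofuran-2(3H)-one
Product: 15 (3R,4R,5R)-3-[3,4-bis(benzyloxy)benzyl]-4-(3,4-dimethoxybenzyl)-5-(l-menthyloxy)dihydrofuran-2(3H)-one
Conditions: Raney Ni (W-2, excess, washed neutral), EtOH/THF, rt, no added H2; stopped when 14 is consumed
Reagents that add atoms: none
Why: Mozingo-type reductive desulfurisation, in which the benzylic C–S bonds are hydrogenolysed by hydrogen held on the nickel so that the dithiane carbon becomes the C4 benzylic CH2 without touching a stereocentre, and the neutral ambient conditions without added hydrogen should spare the aryl benzyl ethers and the lactone acetal.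

Step 8
Reactants: 15 (3R,4R,5R)-3-[3,4-bis(benzyloxy)benzyl]-4-(3,4-dimethoxybenzyl)-5-(l-menthyloxy)dihydrofuran-2(3H)-one
Product: 17 (3R,4R)-3-[3,4-bis(benzyloxy)benzyl]-4-(3,4-dimethoxybenzyl)dihydrofuran-2(3H)-one, via (2R,3R)-2-[3,4-bis(benzyloxy)benzyl]-3-(3,4-dimethoxybenzyl)-4-hydroxybutanoic acid 16 (not isolated)
Conditions: NaBH4, KOH, EtOH/THF/H2O, 0 °C → rt; then aq HCl to pH 1–2, rt
Reagents that add atoms: none
Why: Saponification of the acylal-type lactone releases menthol and unmasks C5 as an aldehyde that borohydride should reduce at once to the primary alcohol, and acidification lactonises γ-hydroxy acid 16 (reductive acetal excision, then acid-catalysed lactonisation), so C5 becomes CH2 while C3 (α to a carboxylate) and C4 (the aldehyde being reduced faster than it enolises) should keep their configuration.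

Step 9
Reactants: 17 (3R,4R)-3-[3,4-bis(benzyloxy)benzyl]-4-(3,4-dimethoxybenzyl)dihydrofuran-2(3H)-one
Product: 18 3'-O-demethylarctigenin, (3R,4R)-3-(3,4-dihydroxybenzyl)-4-(3,4-dimethoxybenzyl)dihydrofuran-2(3H)-one
Conditions: H2 (1 atm), 10% Pd/C, EtOAc/EtOH, rt; filtered and concentrated under Ar
Reagents that add atoms: none
Why: Catalytic hydrogenolysis of the two aryl benzyl ethers over Pd/C releases the catechol, while the lactone, the methyl ethers and the benzylic C–C bonds are inert, so C3 and C4 are not touched.

**Compound list**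

1 | furfural | O=Cc1ccco1 | starting material
2 | furfural endoperoxide, 2,3,7-trioxabicyclo[2.2.1]hept-5-ene-1-carbaldehyde (racemic) | O=CC12C=CC(OO1)O2 | intermediate
3 | 5-hydroxyfuran-2(5H)-one (racemic) | O=C1C=CC(O)O1 | intermediate
4 | (−)-menthol, (1R,2S,5R)-2-isopropyl-5-methylcyclohexanol | CC(C)[C@@H]1CC[C@@H](C)C[C@H]1O | starting material
5 | (5S)-5-(l-menthyloxy)furan-2(5H)-one | O=C1C=C[C@@H](O[C@@H]2C[C@H](C)CC[C@H]2C(C)C)O1 | intermediate
6 | (5R)-5-(l-menthyloxy)furan-2(5H)-one | O=C1C=C[C@H](O[C@@H]2C[C@H](C)CC[C@H]2C(C)C)O1 | intermediate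
7 | veratraldehyde | COc1ccc(C=O)cc1OC | starting material
8 | 2-(3,4-dimethoxyphenyl)-1,3-dithiane | COc1ccc(C2SCCCS2)cc1OC | intermediate
9 | 3,4-bis(benzyloxy)benzaldehyde | O=Cc1ccc(OCc2ccccc2)c(OCc2ccccc2)c1 | starting material
10 | 3,4-bis(benzyloxy)benzyl alcohol | OCc1ccc(OCc2ccccc2)c(OCc2ccccc2)c1 | intermediate
11 | 3,4-bis(benzyloxy)benzyl bromide | BrCc1ccc(OCc2ccccc2)c(OCc2ccccc2)c1 | intermediate
12 | 2-lithio-2-(3,4-dimethoxyphenyl)-1,3-dithiane | [Li]C1(SCCCS1)c1ccc(OC)c(OC)c1 | intermediate
13 | lithium enolate of the 1,4-adduct, (4R,5R)-4-[2-(3,4-dimethoxyphenyl)-1,3-dithian-2-yl]-5-(l-menthyloxy)-4,5-dihydrofuran-2-olate lithium | COc1ccc(C2(SCCCS2)[C@H]3[C@H](O[C@@H]4C[C@H](C)CC[C@H]4C(C)C)OC(O[Li])=C3)cc1OC | intermediate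
14 | (3R,4R,5R)-3-[3,4-bis(benzyloxy)benzyl]-4-[2-(3,4-dimethoxyphenyl)-1,3-dithian-2-yl]-5-(l-menthyloxy)dihydrofuran-2(3H)-one | COc1ccc(C2(SCCCS2)[C@H]3[C@H](O[C@@H]4C[C@H](C)CC[C@H]4C(C)C)OC(=O)[C@@H]3Cc3ccc(OCc4ccccc4)c(OCc4ccccc4)c3)cc1OC | intermediate
15 | (3R,4R,5R)-3-[3,4-bis(benzyloxy)benzyl]-4-(3,4-dimethoxybenzyl)-5-(l-menthyloxy)dihydrofuran-2(3H)-one | COc1ccc(C[C@H]2[C@H](O[C@@H]3C[C@H](C)CC[C@H]3C(C)C)OC(=O)[C@@H]2Cc2ccc(OCc3ccccc3)c(OCc3ccccc3)c2)cc1OC | intermediate
16 | (2R,3R)-2-[3,4-bis(benzyloxy)benzyl]-3-(3,4-dimethoxybenzyl)-4-hydroxybutanoic acid | COc1ccc(C[C@@H](CO)[C@@H](Cc2ccc(OCc3ccccc3)c(OCc3ccccc3)c2)C(=O)O)cc1OC | intermediate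
17 | (3R,4R)-3-[3,4-bis(benzyloxy)benzyl]-4-(3,4-dimethoxybenzyl)dihydrofuran-2(3H)-one | COc1ccc(C[C@H]2COC(=O)[C@@H]2Cc2ccc(OCc3ccccc3)c(OCc3ccccc3)c2)cc1OC | intermediate
18 | 3'-O-demethylarctigenin, (3R,4R)-3-(3,4-dihydroxybenzyl)-4-(3,4-dimethoxybenzyl)dihydrofuran-2(3H)-one | COc1ccc(C[C@H]2COC(=O)[C@@H]2Cc2ccc(O)c(O)c2)cc1OC | target

**Step count**

Total: 9 steps. Longest linear sequence: 6 steps (1, 2, 6, 7, 8, 9 from furfural, or 4, 5, 6, 7, 8, 9 from 3,4-bis(benzyloxy)benzaldehyde).

**Steps most likely to fail**

Step 6 (key step). The enolate 13 may be trapped poorly: proton transfer to the enolate from product or unreacted dithiane, O-alkylation, or fragmentation of the enolate on warming can compete with C-benzylation, and some 1,2-addition to the lactone carbonyl may occur. The fallback sets out from 6 and 8 and comes back at 14, and it separates the two bond formations. Lithiated dithiane 12 is added to 6 at −78 °C and the enolate is protonated with aq NH4Cl, which should give the isolated Michael adduct (4R,5R)-4-[2-(3,4-dimethoxyphenyl)-1,3-dithian-2-yl]-5-(l-menthyloxy)dihydrofuran-2(3H)-one F1. F1 is then deprotonated with LDA in THF/DMPU at −78 °C to regenerate enolate 13 in the absence of other acidic species, and 13 is alkylated with bromide 11 to return to 14, with the C4 group again directing the benzyl group trans.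

Step 7. The aryl benzyl ethers may be hydrogenolysed on nickel alongside C–S cleavage, or desulfurisation may stop at thiol or thioether stages. The fallback sets out from 14 and comes back at 18, and it changes the order of the end game so that benzyl loss is wanted instead of avoided. Compound 14 is first submitted to the NaBH4/KOH then HCl conditions of step 8, which should give, through the hydroxy acid (2R,3R)-2-[3,4-bis(benzyloxy)benzyl]-3-[2-(3,4-dimethoxyphenyl)-1,3-dithian-2-yl]-4-hydroxybutanoic acid F2, the dithianyl lactone (3R,4R)-3-[3,4-bis(benzyloxy)benzyl]-4-[2-(3,4-dimethoxyphenyl)-1,3-dithian-2-yl]dihydrofuran-2(3H)-one F3. F3 is then heated with excess Raney Ni under H2 in EtOH so that desulfurisation and O-debenzylation take place in one operation and give 18 directly; steps 8 and 9 are then not needed.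

Step 8. C4 may epimerise through enolisation of the transient C5 aldehyde in hydroxide before hydride is delivered, or the hindered acylal may open so slowly that the borohydride is consumed first. The fallback sets out from 15 and comes back at 17, and it removes the acetal under acid instead of base. Hydrolysis with 2 M HCl in dioxane at 60 °C should release menthol and give the lactol (3R,4R)-3-[3,4-bis(benzyloxy)benzyl]-4-(3,4-dimethoxybenzyl)-5-hydroxydihydrofuran-2(3H)-one F4 as a mixture of C5 epimers. This pseudo-acid is reduced with NaBH4 in EtOH at 0 °C without added hydroxide to hydroxy acid 16, which lactonises to 17 on acidification.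

**Further compounds**

F1 | step 6 | (4R,5R)-4-[2-(3,4-dimethoxyphenyl)-1,3-dithian-2-yl]-5-(l-menthyloxy)dihydrofuran-2(3H)-one | COc1ccc(C2(SCCCS2)[C@H]3[C@H](O[C@@H]4C[C@H](C)CC[C@H]4C(C)C)OC(=O)C3)cc1OC
F2 | step 7 | (2R,3R)-2-[3,4-bis(benzyloxy)benzyl]-3-[2-(3,4-dimethoxyphenyl)-1,3-dithian-2-yl]-4-hydroxybutanoic acid | COc1ccc(C2(SCCCS2)[C@@H](CO)[C@@H](Cc3ccc(OCc4ccccc4)c(OCc4ccccc4)c3)C(=O)O)cc1OC
F3 | step 7 | (3R,4R)-3-[3,4-bis(benzyloxy)benzyl]-4-[2-(3,4-dimethoxyphenyl)-1,3-dithian-2-yl]dihydrofuran-2(3H)-one | COc1ccc(C2(SCCCS2)[C@H]3COC(=O)[C@@H]3Cc3ccc(OCc4ccccc4)c(OCc4ccccc4)c3)cc1OC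
F4 | step 8 | (3R,4R)-3-[3,4-bis(benzyloxy)benzyl]-4-(3,4-dimethoxybenzyl)-5-hydroxydihydrofuran-2(3H)-one (C5 epimer mixture) | COc1ccc(C[C@H]2C(O)OC(=O)[C@@H]2Cc2ccc(OCc3ccccc3)c(OCc3ccccc3)c2)cc1OC
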